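**Retrosynthetic overview**

1. Target 15 comes from the all-trans alcohol 14 by an inverting Mitsunobu tigloylation at C4, and 14 from 13 by selective hydrogenation of the isopropenyl group on C5.
2. 13 comes from the acyclic (Z)-4-oxo-2-enal 12 by an intramolecular carbonyl-ene closure that forms the C4–C5 bond and the cyclohexenone, the only ring made in the route; C4 and C5 are set from C6 in this one event.
3. 12 comes from the 2,3-disubstituted furan 10 by singlet-oxygen ring opening; the furan ring of 1 is opened before the carbocycle is closed.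
4. 10 comes from 3-furanmethanol 1 (C1–C4 and C7) and prenal 3 (C5, C6 and the isopropyl carbons) by a catalytic asymmetric furylzinc addition that sets C6, the one stereocentre made by catalysis, followed by acetate and tiglate installation.
5. Enabling feature: the vicinal ring carbons C4 (oxygen-bearing) and C5 (isopropyl-bearing) are an aldehyde/prenyl ene retron, and the ring segment C1(=O)–C2=C3–C4 is a cis-ene-dicarbonyl, i.e. an oxidised furan that fixes the Z geometry needed for closure.

Key step: step 7

Remark on the chemistry: ring positions are numbered C1 (C=O), C2 (carrying C7H2–O), C3 (=CH), C4 (CH–O), C5 (CH–isopropyl), C6 (CH–OAc). The SMILES corresponds to the (4S,5S,6R) isomer, with the C4 oxygen cis and the C6 oxygen trans to the isopropyl group. Both unsaturated esters are tiglates; "tigloyl" means (2E)-2-methylbut-2-enoyl. The facial sense assumed for the amino-alcohol catalyst in step 2 is that of its dialkylzinc additions; its enantiomer would be used if the opposite sense were met.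

**Route**

Step 1
Reactants: 1 furan-3-ylmethanol
Product: 2 tert-butyl(furan-3-ylmethoxy)dimethylsilane
Conditions: TBSCl, imidazole, CH2Cl2, 0 °C to rt
Reagents that add atoms: tert-butyldimethylsilyl chloride, CC(C)(C)[Si](C)(C)Cl
Why: Silyl ether protection of the primary alcohol; the ether oxygen later serves as the directing group for lithiation and no stereocentre is involved.

Step 2
Reactants: 2 tert-butyl(furan-3-ylmethoxy)dimethylsilane; 3 3-methylbut-2-enal (prenal)
Product: 6 (1R)-1-[3-({[tert-butyl(dimethyl)silyl]oxy}methyl)furan-2-yl]-3-methylbut-2-en-1-ol, via 2-furyllithium 4 (not isolated), via ethyl(2-furyl)zinc 5 (not isolated)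
Conditions: n-BuLi, t-BuOMe, −78 to 0 °C; EtZnCl (from Et2Zn + ZnCl2), −78 to 0 °C; N,N,N′,N′-tetraethylethylenediamine, (2S)-3-exo-morpholinoisoborneol (5 mol %), toluene; then 3, 0 °C; H2O
Reagents that add atoms: none
Why: Oxygen-directed C2 lithiation of the 3-(silyloxymethyl)furan (kept cold and free of HMPA so that no 1,4 O-to-C silyl shift intervenes), transmetalation to the mixed ethyl(furyl)zinc and amino-alcohol-catalysed enantioselective heteroaryl transfer to the enal carbonyl (catalytic asymmetric arylzinc addition) should give the 1,2-adduct, the chiral zinc aminoalkoxide directing the furyl group to the Si face of 3 so that C6 is set as (R).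

Step 3
Reactants: 6 (1R)-1-[3-({[tert-butyl(dimethyl)silyl]oxy}methyl)furan-2-yl]-3-methylbut-2-en-1-ol
Product: 7 (1R)-1-[3-({[tert-butyl(dimethyl)silyl]oxy}methyl)furan-2-yl]-3-methylbut-2-en-1-yl acetate
Conditions: Ac2O, Et3N, 4-(dimethylamino)pyridine (cat.), CH2Cl2, 0 °C
Reagents that add atoms: acetic anhydride, CC(=O)OC(C)=O
Why: Nucleophile-catalysed O-acylation of the secondary alcohol proceeds with retention, and the basic medium avoids ionisation of the furfuryl/allylic C–O bond.

Step 4
Reactants: 7 (1R)-1-[3-({[tert-butyl(dimethyl)silyl]oxy}methyl)furan-2-yl]-3-methylbut-2-en-1-yl acetate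
Product: 8 (1R)-1-[3-(hydroxymethyl)furan-2-yl]-3-methylbut-2-en-1-yl acetate
Conditions: Bu4NF, AcOH, THF, 0 °C
Reagents that add atoms: none
Why: Fluoride-mediated Si–O cleavage buffered with acetic acid should free the primary alcohol without acetate migration and without ionisation at C6, which would let the new hydroxyl close a cyclic ether.

Step 5
Reactants: 8 (1R)-1-[3-(hydroxymethyl)furan-2-yl]-3-methylbut-2-en-1-yl acetate; 9 tiglic acid
Product: 10 {2-[(1R)-1-acetoxy-3-methylbut-2-en-1-yl]furan-3-yl}methyl (2E)-2-methylbut-2-enoate
Conditions: DCC, 4-(dimethylamino)pyridine (cat.), CH2Cl2, 0 °C to rt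
Reagents that add atoms: none
Why: Steglich esterification of the unhindered primary alcohol runs under neutral conditions that leave the (E) geometry of the acid and the labile C6 acetate untouched.

Step 6
Reactants: 10 {2-[(1R)-1-acetoxy-3-methylbut-2-en-1-yl]furan-3-yl}methyl (2E)-2-methylbut-2-enoate
Product: 12 (2Z,5R)-5-acetoxy-7-methyl-4-oxo-3-(tigloyloxymethyl)octa-2,6-dienal, via furan endoperoxide 11 (not isolated)
Conditions: O2, hν (white LED), 5,10,15,20-tetraphenylporphyrin (cat.), CH2Cl2, −78 °C; then Me2S, −78 to 0 °C; used at once without chromatography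
Reagents that add atoms: dioxygen, O=O
Why: The [4+2] cycloaddition of singlet oxygen to the electron-rich 2,3-dialkylfuran should be much faster than its ene reaction with the acetoxy-deactivated trisubstituted alkene or the tiglate, and sulfide reduction of the endoperoxide (oxidative furan ring opening) unveils the cis-ene-dicarbonyl with the Z geometry inherited from the ring, under neutral conditions that do not touch C6.

Step 7
Reactants: 12 (2Z,5R)-5-acetoxy-7-methyl-4-oxo-3-(tigloyloxymethyl)octa-2,6-dienal
Product: 13 (4R,5S,6R)-6-acetoxy-4-hydroxy-5-(prop-1-en-2-yl)-2-(tigloyloxymethyl)cyclohex-2-en-1-one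
Conditions: Me2AlCl (2.5 equiv), CH2Cl2, −78 to −40 °C; then 1 M HCl, 0 °C
Reagents that add atoms: none
Why: Me2AlCl activates the aldehyde of the vinylogous glyoxal 12, the nucleophilic end of the trisubstituted alkene (C5) bonds to the aldehyde carbon (C4) while a hydrogen of an allylic methyl group passes to the carbonyl oxygen through a six-membered array, and the reagent scavenges that proton as methane, so that the isopropenyl group and the C4 carbinol appear together. The closest known reaction type is the Lewis-acid-promoted intramolecular carbonyl-ene closure of unsaturated aldehydes onto a prenyl terminus (citronellal to isopulegol, neral to isopiperitenol), here with a more electrophilic enophile. The cyclohexenone closes in the 6-exo-trig mode at the aldehyde carbon with the attacking alkene also exocyclic; attack at C3 would be a 5-endo-trig conjugate closure and attack at the ketone a three-membered ring, so no other intramolecular path is open. C5 is controlled by C6 through allylic 1,3-strain: the C6–H bond eclipses the alkene to avoid the cis methyl group, the tether and the acetoxy group then lie on opposite alkene faces, and bond formation anti to OAc gives the 5,6-trans (5S) arrangement. C4 is controlled by the half-chair transition state in which the aluminium-bound oxygen sits pseudo-equatorial, gauche to the reacting alkene, which should give the 4,5-trans (4R) alcohol as in the isopulegol and trans-isopiperitenol closures. The step needs retention of the Z geometry and of the C6 configuration, which the furan origin of the alkene, the non-basic medium and the low temperature are expected to secure.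

Step 8
Reactants: 13 (4R,5S,6R)-6-acetoxy-4-hydroxy-5-(prop-1-en-2-yl)-2-(tigloyloxymethyl)cyclohex-2-en-1-one
Product: 14 (4R,5S,6R)-6-acetoxy-4-hydroxy-5-isopropyl-2-(tigloyloxymethyl)cyclohex-2-en-1-one
Conditions: H2 (1 atm), RhCl(PPh3)3 (5 mol %), toluene, rt
Reagents that add atoms: none
Why: Homogeneous hydrogenation with RhCl(PPh3)3 reduces the 1,1-disubstituted isopropenyl alkene far faster than trisubstituted conjugated alkenes (the carvone to carvotanacetone selectivity), so the enone and the tiglate should remain and no stereocentre is touched.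

Step 9
Reactants: 14 (4R,5S,6R)-6-acetoxy-4-hydroxy-5-isopropyl-2-(tigloyloxymethyl)cyclohex-2-en-1-one; 9 tiglic acid
Product: 15 (4S,5S,6R)-6-acetoxy-5-isopropyl-4-(tigloyloxy)-2-(tigloyloxymethyl)cyclohex-2-en-1-one
Conditions: PPh3, DIAD, toluene, 0 °C to rt
Reagents that add atoms: none
Why: Mitsunobu esterification activates the allylic C4 hydroxyl as an oxyphosphonium ion that tiglate displaces by SN2 with inversion (4R to 4S), turning the all-trans alcohol into the 4,5-cis tiglate of the target; approach is easier than in a saturated ring because C3 is trigonal and only one axial hydrogen (on C6) flanks the trajectory.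

**Compound list**

1 | furan-3-ylmethanol (3-furanmethanol) | OCc1ccoc1 | starting material
2 | tert-butyl(furan-3-ylmethoxy)dimethylsilane | CC(C)(C)[Si](C)(C)OCc1ccoc1 | intermediate
3 | 3-methylbut-2-enal (prenal) | CC(C)=CC=O | starting material
4 | [3-({[tert-butyl(dimethyl)silyl]oxy}methyl)furan-2-yl]lithium | [Li]c1occc1CO[Si](C)(C)C(C)(C)C | intermediate
5 | ethyl[3-({[tert-butyl(dimethyl)silyl]oxy}methyl)furan-2-yl]zinc | CC[Zn]c1occc1CO[Si](C)(C)C(C)(C)C | intermediate
6 | (1R)-1-[3-({[tert-butyl(dimethyl)silyl]oxy}methyl)furan-2-yl]-3-methylbut-2-en-1-ol | CC(C)(C)[Si](C)(C)OCc1ccoc1[C@H](O)C=C(C)C | intermediate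
7 | (1R)-1-[3-({[tert-butyl(dimethyl)silyl]oxy}methyl)furan-2-yl]-3-methylbut-2-en-1-yl acetate | CC(C)(C)[Si](C)(C)OCc1ccoc1[C@H](OC(C)=O)C=C(C)C | intermediate
8 | (1R)-1-[3-(hydroxymethyl)furan-2-yl]-3-methylbut-2-en-1-yl acetate | OCc1ccoc1[C@H](OC(C)=O)C=C(C)C | intermediate
9 | tiglic acid, (2E)-2-methylbut-2-enoic acid | C/C=C(\C)C(=O)O | starting material
10 | {2-[(1R)-1-acetoxy-3-methylbut-2-en-1-yl]furan-3-yl}methyl (2E)-2-methylbut-2-enoate | C/C=C(\C)C(=O)OCc1ccoc1[C@H](OC(C)=O)C=C(C)C | intermediate
11 | {1-[(1R)-1-acetoxy-3-methylbut-2-en-1-yl]-2,3,7-trioxabicyclo[2.2.1]hept-5-en-6-yl}methyl (2E)-2-methylbut-2-enoate (furan endoperoxide, bridgehead configuration not defined) | C/C=C(\C)C(=O)OCC1=CC2OOC1(O2)[C@H](OC(C)=O)C=C(C)C | intermediate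
12 | (2Z,5R)-5-acetoxy-7-methyl-4-oxo-3-(tigloyloxymethyl)octa-2,6-dienal | C/C=C(\C)C(=O)OC/C(=C/C=O)C(=O)[C@H](OC(C)=O)C=C(C)C | intermediate
13 | (4R,5S,6R)-6-acetoxy-4-hydroxy-5-(prop-1-en-2-yl)-2-(tigloyloxymethyl)cyclohex-2-en-1-one | C/C=C(\C)C(=O)OCC1=C[C@@H](O)[C@H](C(C)=C)[C@@H](OC(C)=O)C1=O | intermediate
14 | (4R,5S,6R)-6-acetoxy-4-hydroxy-5-isopropyl-2-(tigloyloxymethyl)cyclohex-2-en-1-one | C/C=C(\C)C(=O)OCC1=C[C@@H](O)[C@H](C(C)C)[C@@H](OC(C)=O)C1=O | intermediate
15 | (4S,5S,6R)-6-acetoxy-5-isopropyl-4-(tigloyloxy)-2-(tigloyloxymethyl)cyclohex-2-en-1-one | C/C=C(\C)C(=O)OCC1=C[C@H](OC(=O)/C(C)=C/C)[C@H](C(C)C)[C@@H](OC(C)=O)C1=O | target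

**Step count**

Total step count: 9. Longest linear sequence: 9 steps (1 to 15).

**Steps most likely to fail**

Step 7. What may go wrong: poor facial selectivity at the aldehyde carbon during ring closure (the aluminium-bound oxygen taking the pseudo-axial instead of the pseudo-equatorial position), so that the 4,5-cis alcohol forms beside or in place of 13. Fallback: setting out from 12, the closure is accepted as it comes and the endgame is made stereoconvergent. The cis epimer, (4S,5S,6R)-6-acetoxy-4-hydroxy-5-(prop-1-en-2-yl)-2-(tigloyloxymethyl)cyclohex-2-en-1-one F1, is separated and hydrogenated with H2 and RhCl(PPh3)3 to (4S,5S,6R)-6-acetoxy-4-hydroxy-5-isopropyl-2-(tigloyloxymethyl)cyclohex-2-en-1-one F2. F2 is then esterified with 9 under Steglich conditions (DCC, 4-(dimethylamino)pyridine), that is with retention at C4, and the sequence comes back to the route at 15. Any trans epimer continues through steps 8 and 9, so inversion serves one epimer and retention the other.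

Step 9. What may go wrong: slow SN2 displacement at the hindered allylic C4 by the weakly acidic tiglic acid, leaving room for elimination towards a dienone and phenol or for ionisation with loss of stereospecificity. Fallback: setting out from 14, inversion is separated from tigloylation. A Mitsunobu reaction with the more acidic chloroacetic acid (PPh3, DIAD) should give the inverted ester (4S,5S,6R)-6-acetoxy-4-(chloroacetoxy)-5-isopropyl-2-(tigloyloxymethyl)cyclohex-2-en-1-one F3. Selective removal of the chloroacetate with thiourea and NaHCO3 in ethanol, which spares acetate and tiglate, gives the cis alcohol F2. Steglich esterification of F2 with 9 (DCC, 4-(dimethylamino)pyridine), with retention, comes back to the route at 15.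

Step 2. What may go wrong: insufficient enantioselectivity in the furyl transfer, since an ortho-substituted heteroarylzinc and a β,β-disubstituted enal are both demanding partners for the amino-alcohol catalyst. Fallback: setting out from 2, lithiation as before and direct addition of 4 to 3 without zinc or ligand gives the racemic alcohol 1-[3-({[tert-butyl(dimethyl)silyl]oxy}methyl)furan-2-yl]-3-methylbut-2-en-1-ol F4. A Sharpless-type kinetic resolution of this 2-furylcarbinol (Ti(OiPr)4, L-(+)-diisopropyl tartrate, t-BuOOH, CH2Cl2, −20 °C) should consume the (S)-enantiomer by oxidative ring expansion (Achmatowicz-type) to (2S)-4-({[tert-butyl(dimethyl)silyl]oxy}methyl)-6-hydroxy-2-(2-methylprop-1-en-1-yl)-2H-pyran-3(6H)-one F5 and leave the (R)-alcohol, which comes back to the route at 6. The competing allylic-alcohol epoxidation is expected to be slow because the alkene carries a cis methyl group.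

Further compounds
F1 | step 7 | (4S,5S,6R)-6-acetoxy-4-hydroxy-5-(prop-1-en-2-yl)-2-(tigloyloxymethyl)cyclohex-2-en-1-one | C/C=C(\C)C(=O)OCC1=C[C@H](O)[C@H](C(C)=C)[C@@H](OC(C)=O)C1=O
F2 | step 7 | (4S,5S,6R)-6-acetoxy-4-hydroxy-5-isopropyl-2-(tigloyloxymethyl)cyclohex-2-en-1-one | C/C=C(\C)C(=O)OCC1=C[C@H](O)[C@H](C(C)C)[C@@H](OC(C)=O)C1=O
F3 | step 9 | (4S,5S,6R)-6-acetoxy-4-(chloroacetoxy)-5-isopropyl-2-(tigloyloxymethyl)cyclohex-2-en-1-one | C/C=C(\C)C(=O)OCC1=C[C@H](OC(=O)CCl)[C@H](C(C)C)[C@@H](OC(C)=O)C1=O
F4 | step 2 | racemic 1-[3-({[tert-butyl(dimethyl)silyl]oxy}methyl)furan-2-yl]-3-methylbut-2-en-1-ol | CC(C)(C)[Si](C)(C)OCc1ccoc1C(O)C=C(C)C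
F5 | step 2 | (2S)-4-({[tert-butyl(dimethyl)silyl]oxy}methyl)-6-hydroxy-2-(2-methylprop-1-en-1-yl)-2H-pyran-3(6H)-one | O=C1C(CO[Si](C)(C)C(C)(C)C)=CC(O)O[C@H]1C=C(C)C
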